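**Plan**
- Retrosynthesis: cut the acrylate C–O bond (acid 20, chiral pool), take the acrylic acid back to a CH2CH2OPMB arm, then cut both ring bonds C8a–C4a and C2–C3 of the octahydronaphthalene at once to reach the acyclic (2E,4E)-trienal 14.
- Enabling feature: ring A is a 3-methylidenecyclohexan-1-ol (C2–OH, C3H2, C4=CH2), the product pattern of a type II carbonyl-ene closure. C8a–C4a joins the carbon β to the former formyl group to the carbon that carried a prenyl terminus, the product pattern of an enal/prenyl ene reaction. The two prenyl methyls of 14 become C3 and the exocyclic CH2.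
- Forward: but-2-yne-1,4-diol → Z-iodoalkene → Negishi coupling → enal 8 → HWE/DIBAL-H/MnO2 → 14. One flask then closes ring B (C8a–C4a) and ring A (C2–C3). Acylation with 20, arm oxidation, α-methylenation, Pinnick oxidation and acidic deprotection finish the route.
- Stereochemistry: the ring-alkene geometry comes from trans-hydroalumination/iodination and the 2E-enal from the HWE step. The absolute configuration comes from a chiral oxazaborolidinium that selects the enal face. C4a, C1 and C2 then follow from the chair ene and bicyclic carbonyl-ene transition states. The side-chain (S)-centre comes from (S)-butane-1,2,4-triol acetonide.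

Key step: step 9

Remark: ring positions are numbered as in octahydronaphthalene 16 (C1 arm, C2 oxygen, C4 methylidene, C4a/C8a fusion, C7 CH2O); chain positions as in decatrienal 14.
Assumption: the diphenylprolinol-derived oxazaborolidinium is taken as whichever antipode leaves the Re face of C3 of 14 open.
Assumption: 5, 9, 10 and 17 are taken as catalogue chemicals.

**Route**

Step 1
Reactants: 1 but-2-yne-1,4-diol
Product: 2 4-{[tert-butyl(dimethyl)silyl]oxy}but-2-yn-1-ol
Conditions: NaH (1.0 equiv), THF, 0 °C; TBSCl (1.0 equiv), 0 °C → rt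
Reagents that add atoms: tert-butyl(chloro)dimethylsilane (TBSCl), CC(C)(C)[Si](C)(C)Cl
Why: O-silylation of the sparingly soluble monosodium alkoxide of a symmetrical diol should stop at the mono-ether.

Step 2
Reactants: 2 4-{[tert-butyl(dimethyl)silyl]oxy}but-2-yn-1-ol
Product: 4 (2Z)-4-{[tert-butyl(dimethyl)silyl]oxy}-3-iodobut-2-en-1-ol, via cyclic vinylalanate 3 (not isolated)
Conditions: Red-Al (1.5 equiv), THF, 0 °C → rt; then I2 (2 equiv), THF, −78 → 0 °C
Reagents that add atoms: iodine, II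
Why: Hydroxyl-directed trans-hydroalumination puts hydride on C2 and aluminium on C3 in a five-membered alkoxyalanate, and iododealumination with retention fixes the Z geometry (CH2OH cis to I).

Step 3
Reactants: 4 (2Z)-4-{[tert-butyl(dimethyl)silyl]oxy}-3-iodobut-2-en-1-ol; 5 5-bromo-2-methylpent-2-ene
Product: 7 (2E)-3-({[tert-butyl(dimethyl)silyl]oxy}methyl)-7-methylocta-2,6-dien-1-ol, via (4-methylpent-3-en-1-yl)zinc bromide 6 (not isolated)
Conditions: 5 (2.5 equiv), Zn dust, LiCl, THF, 40 °C; then 4, Pd(dppf)Cl2 (5 mol %), THF, 50 °C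
Reagents that add atoms: none
Why: Negishi sp3–sp2 coupling should proceed with retention at the alkenyl iodide, so the homoprenyl chain ends cis to CH2OH; the excess organozinc covers the free hydroxyl.

Step 4
Reactants: 7 (2E)-3-({[tert-butyl(dimethyl)silyl]oxy}methyl)-7-methylocta-2,6-dien-1-ol
Product: 8 (2E)-3-({[tert-butyl(dimethyl)silyl]oxy}methyl)-7-methylocta-2,6-dienal
Conditions: activated MnO2 (15 equiv), CH2Cl2, rt
Reagents that add atoms: none
Why: Allylic oxidation on MnO2 is neutral and should keep the alkene geometry (CHO cis to the chain), as in nerol-to-neral oxidations.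

Step 5
Reactants: 9 triethyl phosphonoacetate; 10 1-[(2-bromoethoxy)methyl]-4-methoxybenzene
Product: 11 ethyl 2-(diethoxyphosphoryl)-4-[(4-methoxyphenyl)methoxy]butanoate (racemic)
Conditions: NaH (1.1 equiv), DMF, 0 °C; then 10 (0.8 equiv), NaI (10 mol %), 60 °C
Reagents that add atoms: none
Why: C-alkylation of the stabilised phosphonoacetate anion by a primary halide (iodide formed in situ), with the phosphonate in excess against dialkylation.

Step 6
Reactants: 8 (2E)-3-({[tert-butyl(dimethyl)silyl]oxy}methyl)-7-methylocta-2,6-dienal; 11 ethyl 2-(diethoxyphosphoryl)-4-[(4-methoxyphenyl)methoxy]butanoate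
Product: 12 ethyl (2E,4E)-5-({[tert-butyl(dimethyl)silyl]oxy}methyl)-2-{2-[(4-methoxyphenyl)methoxy]ethyl}-9-methyldeca-2,4,8-trienoate
Conditions: 11 (1.3 equiv), NaH (1.2 equiv), THF, 0 °C; then 8, −78 → 0 °C
Reagents that add atoms: none
Why: Horner–Wadsworth–Emmons olefination of a stabilised phosphonate should place the ester trans to the dienyl residue (2E); the pre-formed anion and low temperature spare the γ-hydrogens of 8.

Step 7
Reactants: 12 ethyl (2E,4E)-5-({[tert-butyl(dimethyl)silyl]oxy}methyl)-2-{2-[(4-methoxyphenyl)methoxy]ethyl}-9-methyldeca-2,4,8-trienoate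
Product: 13 (2E,4E)-5-({[tert-butyl(dimethyl)silyl]oxy}methyl)-2-{2-[(4-methoxyphenyl)methoxy]ethyl}-9-methyldeca-2,4,8-trien-1-ol
Conditions: DIBAL-H (2.5 equiv), CH2Cl2, −78 °C; Rochelle salt work-up
Reagents that add atoms: none
Why: DIBAL-H reduces the conjugated ester 1,2 to the allylic alcohol and leaves silyl and PMB ethers alone.

Step 8
Reactants: 13 (2E,4E)-5-({[tert-butyl(dimethyl)silyl]oxy}methyl)-2-{2-[(4-methoxyphenyl)methoxy]ethyl}-9-methyldeca-2,4,8-trien-1-ol
Product: 14 (2E,4E)-5-({[tert-butyl(dimethyl)silyl]oxy}methyl)-2-{2-[(4-methoxyphenyl)methoxy]ethyl}-9-methyldeca-2,4,8-trienal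
Conditions: activated MnO2 (15 equiv), CH2Cl2, rt
Reagents that add atoms: none
Why: Chemoselective MnO2 oxidation of the dienylic alcohol should give the thermodynamically preferred 2E-dienal without touching the 4,5- or 8,9-alkenes.

Step 9
Reactants: 14 (2E,4E)-5-({[tert-butyl(dimethyl)silyl]oxy}methyl)-2-{2-[(4-methoxyphenyl)methoxy]ethyl}-9-methyldeca-2,4,8-trienal
Product: 16 (1R,2S,4aS,8aS)-7-({[tert-butyl(dimethyl)silyl]oxy}methyl)-1-{2-[(4-methoxyphenyl)methoxy]ethyl}-4-methylidene-1,2,3,4,4a,5,6,8a-octahydronaphthalen-2-ol, via monocyclic aldehyde 15 (not isolated)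
Conditions: o-tolyl-CBS oxazaborolidine (20 mol %, enantiomer chosen for the configuration of 15), Tf2NH (18 mol %), CH2Cl2, −78 → −40 °C; then Me2AlCl (1.5 equiv), same flask, −78 → −20 °C
Reagents that add atoms: none
Why: Proposed new method: the boron-bound s-trans E-enal of 14 is attacked at C3 by the C8=C9 prenyl alkene while an allylic methyl hydrogen passes suprafacially to C2 (concerted ene or tight zwitterion), giving aldehyde 15 with an isopropenyl group; Me2AlCl then promotes a type II carbonyl-ene reaction in which the isopropenyl CH2 adds to the formyl carbon and the remaining methyl gives a hydrogen to oxygen, leaving the exocyclic methylene. The closest known reaction types are the Me2AlCl-mediated sequential ene annulation of enals with 1,1-disubstituted alkenes (racemic), the Lewis-acid ene cyclisation of activated 1,7-dienes to trans-2-isopropenylcyclohexanes, and oxazaborolidinium-catalysed enantioselective additions to α-substituted enals; new is the chiral catalyst in an intramolecular conjugate ene step. Ring B closes 6-exo-trig at C3 through a chair-like array, and ring A closes 6-exo-trig at the formyl carbon through the bicyclic type II ene transition state. C8a is set by the catalyst, which leaves only the Re face of C3 open; C4a comes out trans to it because the enal and the dimethylvinyl terminus are both pseudo-equatorial; C1 follows from suprafacial hydrogen transfer across the E-configured C2=C3; at C2 the aluminium-bound oxygen must be axial to reach the methyl hydrogen, so the hydroxyl ends axial and cis to the equatorial arm. The step needs 1,4-attack and ene rather than Prins or hetero-Diels–Alder capture: only attack at C3 gives a six-membered ring (C1 would give an eight-membered and C5 a four-membered ring), the 4E geometry holds C3 and the tether cis, and a dihydropyran formed by O-capture should reopen under the Lewis acid.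

Step 10
Reactants: 17 2-[(4S)-2,2-dimethyl-1,3-dioxolan-4-yl]ethan-1-ol
Product: 18 [(4S)-2,2-dimethyl-1,3-dioxolan-4-yl]acetaldehyde
Conditions: Dess–Martin periodinane (1.2 equiv), NaHCO3, CH2Cl2, 0 °C → rt
Reagents that add atoms: none
Why: Buffered Dess–Martin oxidation converts the primary alcohol to the aldehyde without touching the acetonide or the β-stereocentre.

Step 11
Reactants: 18 [(4S)-2,2-dimethyl-1,3-dioxolan-4-yl]acetaldehyde
Product: 19 2-[(4S)-2,2-dimethyl-1,3-dioxolan-4-yl]prop-2-enal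
Conditions: Eschenmoser's salt (2.5 equiv), Et3N (4 equiv), CH2Cl2, rt
Reagents that add atoms: dimethyl(methylidene)ammonium iodide (Eschenmoser's salt), C=[N+](C)C.[I-]
Why: Mannich reaction of the aldehyde enol with the iminium salt and elimination of dimethylamine gives the 2-substituted acrolein; the stereocentre is not the enolised carbon and should stay intact.

Step 12
Reactants: 19 2-[(4S)-2,2-dimethyl-1,3-dioxolan-4-yl]prop-2-enal
Product: 20 2-[(4S)-2,2-dimethyl-1,3-dioxolan-4-yl]prop-2-enoic acid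
Conditions: NaClO2, NaH2PO4, 2-methylbut-2-ene (excess), t-BuOH/H2O, 0 °C → rt
Reagents that add atoms: sodium chlorite, [Na+].[O-]Cl=O
Why: Pinnick oxidation takes α-substituted acroleins to acrylic acids without alkene migration; the buffer keeps the acetonide.

Step 13
Reactants: 16 (1R,2S,4aS,8aS)-7-({[tert-butyl(dimethyl)silyl]oxy}methyl)-1-{2-[(4-methoxyphenyl)methoxy]ethyl}-4-methylidene-1,2,3,4,4a,5,6,8a-octahydronaphthalen-2-ol; 20 2-[(4S)-2,2-dimethyl-1,3-dioxolan-4-yl]prop-2-enoic acid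
Product: 22 (1R,2S,4aS,8aS)-7-({[tert-butyl(dimethyl)silyl]oxy}methyl)-1-{2-[(4-methoxyphenyl)methoxy]ethyl}-4-methylidene-1,2,3,4,4a,5,6,8a-octahydronaphthalen-2-yl 2-[(4S)-2,2-dimethyl-1,3-dioxolan-4-yl]prop-2-enoate, via mixed anhydride 21 (not isolated)
Conditions: 20 (1.5 equiv), 2,4,6-trichlorobenzoyl chloride (1.5 equiv), Et3N, toluene, rt; then 16, DMAP (2 equiv), toluene, rt → 40 °C
Reagents that add atoms: none
Why: Yamaguchi esterification is the standard way to acylate hindered secondary alcohols with α-substituted acrylic acids; no stereocentre is touched.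

Step 14
Reactants: 22 (the PMB ether ester from step 13)
Product: 23 (1R,2S,4aS,8aS)-7-({[tert-butyl(dimethyl)silyl]oxy}methyl)-1-(2-hydroxyethyl)-4-methylidene-1,2,3,4,4a,5,6,8a-octahydronaphthalen-2-yl 2-[(4S)-2,2-dimethyl-1,3-dioxolan-4-yl]prop-2-enoate
Conditions: DDQ (1.3 equiv), CH2Cl2/pH 7 buffer (10:1), 0 °C → rt
Reagents that add atoms: none
Why: Oxidative PMB cleavage by DDQ is orthogonal to the TBS ether, the acetonide, the isolated alkenes and both esters.

Step 15
Reactants: 23 (the primary alcohol from step 14)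
Product: 24 (1R,2S,4aS,8aS)-7-({[tert-butyl(dimethyl)silyl]oxy}methyl)-4-methylidene-1-(2-oxoethyl)-1,2,3,4,4a,5,6,8a-octahydronaphthalen-2-yl 2-[(4S)-2,2-dimethyl-1,3-dioxolan-4-yl]prop-2-enoate
Conditions: Dess–Martin periodinane (1.3 equiv), NaHCO3, CH2Cl2, 0 °C → rt
Reagents that add atoms: none
Why: Buffered Dess–Martin oxidation gives the aldehyde under neutral conditions; the β-centre C1 is not enolisable through this aldehyde.

Step 16
Reactants: 24 (the aldehyde from step 15)
Product: 25 (1S,2S,4aS,8aS)-7-({[tert-butyl(dimethyl)silyl]oxy}methyl)-4-methylidene-1-(3-oxoprop-1-en-2-yl)-1,2,3,4,4a,5,6,8a-octahydronaphthalen-2-yl 2-[(4S)-2,2-dimethyl-1,3-dioxolan-4-yl]prop-2-enoate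
Conditions: Eschenmoser's salt (3 equiv), Et3N (5 equiv), CH2Cl2, rt
Reagents that add atoms: dimethyl(methylidene)ammonium iodide (Eschenmoser's salt), C=[N+](C)C.[I-]
Why: Mannich/elimination α-methylenation acts only at the aldehyde α-CH2; there is no β-leaving group (the acyloxy group is γ), and the C1 descriptor changes only because of CIP priorities.

Step 17
Reactants: 25 (the enal from step 16)
Product: 26 2-[(1S,2S,4aS,8aS)-7-({[tert-butyl(dimethyl)silyl]oxy}methyl)-2-({2-[(4S)-2,2-dimethyl-1,3-dioxolan-4-yl]prop-2-enoyl}oxy)-4-methylidene-1,2,3,4,4a,5,6,8a-octahydronaphthalen-1-yl]prop-2-enoic acid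
Conditions: NaClO2, NaH2PO4, 2-methylbut-2-ene (excess), t-BuOH/H2O, 0 °C → rt
Reagents that add atoms: sodium chlorite, [Na+].[O-]Cl=O
Why: Pinnick oxidation converts the enal to the acrylic acid; the scavenger protects the three other alkenes from hypochlorite.

Step 18
Reactants: 26 (the protected acid from step 17)
Product: 27 2-[(1S,2S,4aS,8aS)-2-{[(3S)-3,4-dihydroxy-2-methylidenebutanoyl]oxy}-7-(hydroxymethyl)-4-methylidene-1,2,3,4,4a,5,6,8a-octahydronaphthalen-1-yl]prop-2-enoic acid (target)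
Conditions: 1 M aq. HCl/THF (1:3), 0 °C → rt; work-up kept acidic, reversed-phase chromatography
Reagents that add atoms: none
Why: Dilute aqueous acid hydrolyses the primary allylic TBS ether and the terminal acetonide in one operation; acid rather than base is chosen because a free 4-hydroxy-2-methylidenebutanoate lactonises under basic conditions.

**Compound list**
1 | but-2-yne-1,4-diol | OCC#CCO | starting material
2 | 4-{[tert-butyl(dimethyl)silyl]oxy}but-2-yn-1-ol | OCC#CCO[Si](C)(C)C(C)(C)C | intermediate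
3 | cyclic vinylalanate, sodium 2,2-bis(2-methoxyethoxy)-3-({[tert-butyl(dimethyl)silyl]oxy}methyl)-2,5-dihydro-1,2-oxaaluminol-2-uide (not isolated) | [Na+].COCCO[Al-]1(OCCOC)OCC=C1CO[Si](C)(C)C(C)(C)C | intermediate
4 | (2Z)-4-{[tert-butyl(dimethyl)silyl]oxy}-3-iodobut-2-en-1-ol | OC/C=C(\I)CO[Si](C)(C)C(C)(C)C | intermediate
5 | 5-bromo-2-methylpent-2-ene | CC(C)=CCCBr | starting material
6 | (4-methylpent-3-en-1-yl)zinc bromide (not isolated) | CC(C)=CCC[Zn]Br | intermediate
7 | (2E)-3-({[tert-butyl(dimethyl)silyl]oxy}methyl)-7-methylocta-2,6-dien-1-ol | OC/C=C(\CCC=C(C)C)CO[Si](C)(C)C(C)(C)C | intermediate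
8 | (2E)-3-({[tert-butyl(dimethyl)silyl]oxy}methyl)-7-methylocta-2,6-dienal | O=C/C=C(\CCC=C(C)C)CO[Si](C)(C)C(C)(C)C | intermediate
9 | triethyl phosphonoacetate | CCOC(=O)CP(=O)(OCC)OCC | starting material
10 | 1-[(2-bromoethoxy)methyl]-4-methoxybenzene | COc1ccc(COCCBr)cc1 | starting material
11 | ethyl 2-(diethoxyphosphoryl)-4-[(4-methoxyphenyl)methoxy]butanoate (racemic) | CCOC(=O)C(CCOCc1ccc(OC)cc1)P(=O)(OCC)OCC | intermediate
12 | ethyl (2E,4E)-5-({[tert-butyl(dimethyl)silyl]oxy}methyl)-2-{2-[(4-methoxyphenyl)methoxy]ethyl}-9-methyldeca-2,4,8-trienoate | CCOC(=O)/C(CCOCc1ccc(OC)cc1)=C/C=C(/CO[Si](C)(C)C(C)(C)C)CCC=C(C)C | intermediate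
13 | (2E,4E)-5-({[tert-butyl(dimethyl)silyl]oxy}methyl)-2-{2-[(4-methoxyphenyl)methoxy]ethyl}-9-methyldeca-2,4,8-trien-1-ol | OC/C(CCOCc1ccc(OC)cc1)=C/C=C(/CO[Si](C)(C)C(C)(C)C)CCC=C(C)C | intermediate
14 | (2E,4E)-5-({[tert-butyl(dimethyl)silyl]oxy}methyl)-2-{2-[(4-methoxyphenyl)methoxy]ethyl}-9-methyldeca-2,4,8-trienal | O=C/C(CCOCc1ccc(OC)cc1)=C/C=C(/CO[Si](C)(C)C(C)(C)C)CCC=C(C)C | intermediate
15 | monocyclic aldehyde, (2R)-2-[(1S,6S)-3-({[tert-butyl(dimethyl)silyl]oxy}methyl)-6-(prop-1-en-2-yl)cyclohex-2-en-1-yl]-4-[(4-methoxyphenyl)methoxy]butanal (not isolated) | COc1ccc(COCC[C@@H](C=O)[C@H]2C=C(CO[Si](C)(C)C(C)(C)C)CC[C@@H]2C(C)=C)cc1 | intermediate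
16 | (1R,2S,4aS,8aS)-7-({[tert-butyl(dimethyl)silyl]oxy}methyl)-1-{2-[(4-methoxyphenyl)methoxy]ethyl}-4-methylidene-1,2,3,4,4a,5,6,8a-octahydronaphthalen-2-ol (trans-fused, arm equatorial, OH axial) | COc1ccc(COCC[C@@H]2[C@H]3C=C(CO[Si](C)(C)C(C)(C)C)CC[C@@H]3C(=C)C[C@@H]2O)cc1 | intermediate
17 | 2-[(4S)-2,2-dimethyl-1,3-dioxolan-4-yl]ethan-1-ol | OCC[C@H]1COC(C)(C)O1 | starting material
18 | [(4S)-2,2-dimethyl-1,3-dioxolan-4-yl]acetaldehyde | O=CC[C@H]1COC(C)(C)O1 | intermediate
19 | 2-[(4S)-2,2-dimethyl-1,3-dioxolan-4-yl]prop-2-enal | C=C(C=O)[C@H]1COC(C)(C)O1 | intermediate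
20 | 2-[(4S)-2,2-dimethyl-1,3-dioxolan-4-yl]prop-2-enoic acid | C=C(C(=O)O)[C@H]1COC(C)(C)O1 | intermediate
21 | mixed anhydride, 2-[(4S)-2,2-dimethyl-1,3-dioxolan-4-yl]prop-2-enoic 2,4,6-trichlorobenzoic anhydride (not isolated) | C=C(C(=O)OC(=O)c1c(Cl)cc(Cl)cc1Cl)[C@H]2COC(C)(C)O2 | intermediate
22 | (1R,2S,4aS,8aS)-7-({[tert-butyl(dimethyl)silyl]oxy}methyl)-1-{2-[(4-methoxyphenyl)methoxy]ethyl}-4-methylidene-1,2,3,4,4a,5,6,8a-octahydronaphthalen-2-yl 2-[(4S)-2,2-dimethyl-1,3-dioxolan-4-yl]prop-2-enoate | COc1ccc(COCC[C@@H]2[C@H]3C=C(CO[Si](C)(C)C(C)(C)C)CC[C@@H]3C(=C)C[C@@H]2OC(=O)C(=C)[C@H]4COC(C)(C)O4)cc1 | intermediate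
23 | (1R,2S,4aS,8aS)-7-({[tert-butyl(dimethyl)silyl]oxy}methyl)-1-(2-hydroxyethyl)-4-methylidene-1,2,3,4,4a,5,6,8a-octahydronaphthalen-2-yl 2-[(4S)-2,2-dimethyl-1,3-dioxolan-4-yl]prop-2-enoate | OCC[C@@H]1[C@H]2C=C(CO[Si](C)(C)C(C)(C)C)CC[C@@H]2C(=C)C[C@@H]1OC(=O)C(=C)[C@H]3COC(C)(C)O3 | intermediate
24 | (1R,2S,4aS,8aS)-7-({[tert-butyl(dimethyl)silyl]oxy}methyl)-4-methylidene-1-(2-oxoethyl)-1,2,3,4,4a,5,6,8a-octahydronaphthalen-2-yl 2-[(4S)-2,2-dimethyl-1,3-dioxolan-4-yl]prop-2-enoate | O=CC[C@@H]1[C@H]2C=C(CO[Si](C)(C)C(C)(C)C)CC[C@@H]2C(=C)C[C@@H]1OC(=O)C(=C)[C@H]3COC(C)(C)O3 | intermediate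
25 | (1S,2S,4aS,8aS)-7-({[tert-butyl(dimethyl)silyl]oxy}methyl)-4-methylidene-1-(3-oxoprop-1-en-2-yl)-1,2,3,4,4a,5,6,8a-octahydronaphthalen-2-yl 2-[(4S)-2,2-dimethyl-1,3-dioxolan-4-yl]prop-2-enoate | C=C(C=O)[C@@H]1[C@H]2C=C(CO[Si](C)(C)C(C)(C)C)CC[C@@H]2C(=C)C[C@@H]1OC(=O)C(=C)[C@H]3COC(C)(C)O3 | intermediate
26 | 2-[(1S,2S,4aS,8aS)-7-({[tert-butyl(dimethyl)silyl]oxy}methyl)-2-({2-[(4S)-2,2-dimethyl-1,3-dioxolan-4-yl]prop-2-enoyl}oxy)-4-methylidene-1,2,3,4,4a,5,6,8a-octahydronaphthalen-1-yl]prop-2-enoic acid | C=C(C(=O)O)[C@@H]1[C@H]2C=C(CO[Si](C)(C)C(C)(C)C)CC[C@@H]2C(=C)C[C@@H]1OC(=O)C(=C)[C@H]3COC(C)(C)O3 | intermediate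
27 | 2-[(1S,2S,4aS,8aS)-2-{[(3S)-3,4-dihydroxy-2-methylidenebutanoyl]oxy}-7-(hydroxymethyl)-4-methylidene-1,2,3,4,4a,5,6,8a-octahydronaphthalen-1-yl]prop-2-enoic acid | C=C(C(=O)O)[C@@H]1[C@H]2C=C(CO)CC[C@@H]2C(=C)C[C@@H]1OC(=O)C(=C)[C@H](O)CO | target

**Step count**
Total: 18 steps. Longest linear sequence: 14 steps (steps 1–4, 6–9, 13–18).

**Steps most likely to fail**

Step 9 (proposed new method). The chiral boron catalyst may not turn over once the alcohol forms, may discriminate the enal faces poorly, or the hydrogen transfer may lose its suprafacial course and scramble C1. Fallback with known chemistry, setting out from 14: Me2AlCl alone (2 equiv, CH2Cl2, −78 → 0 °C), the established sequential ene annulation, should give the racemic aldehyde, i.e. 15 and its enantiomer (2S)-2-[(1R,6R)-3-({[tert-butyl(dimethyl)silyl]oxy}methyl)-6-(prop-1-en-2-yl)cyclohex-2-en-1-yl]-4-[(4-methoxyphenyl)methoxy]butanal F1 (not isolated). This closes to the racemic alcohol, i.e. 16 and its enantiomer (1S,2R,4aR,8aR)-7-({[tert-butyl(dimethyl)silyl]oxy}methyl)-1-{2-[(4-methoxyphenyl)methoxy]ethyl}-4-methylidene-1,2,3,4,4a,5,6,8a-octahydronaphthalen-2-ol F2. Yamaguchi esterification of the racemate with enantiopure acid 20 through 21 then gives 22 and the diastereomeric ester (1S,2R,4aR,8aR)-7-({[tert-butyl(dimethyl)silyl]oxy}methyl)-1-{2-[(4-methoxyphenyl)methoxy]ethyl}-4-methylidene-1,2,3,4,4a,5,6,8a-octahydronaphthalen-2-yl 2-[(4S)-2,2-dimethyl-1,3-dioxolan-4-yl]prop-2-enoate F3. The two are separated by preparative chromatography and the route is rejoined at 22; the acyl group the target needs anyway serves as resolving agent.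

Step 13. Acylation of the axial, flanked secondary hydroxyl may be so slow that DMAP-induced oligomerisation of the acrylate or decay of the mixed anhydride takes over. Fallback, setting out from 16: Dess–Martin oxidation to the ketone (1R,4aS,8aS)-7-({[tert-butyl(dimethyl)silyl]oxy}methyl)-1-{2-[(4-methoxyphenyl)methoxy]ethyl}-4-methylidene-3,4,4a,5,6,8a-hexahydronaphthalen-2(1H)-one F4. NaBH4 (MeOH, −20 °C, axial hydride delivery) then gives the equatorial epimer (1R,2R,4aS,8aS)-7-({[tert-butyl(dimethyl)silyl]oxy}methyl)-1-{2-[(4-methoxyphenyl)methoxy]ethyl}-4-methylidene-1,2,3,4,4a,5,6,8a-octahydronaphthalen-2-ol F5. Mitsunobu esterification with 20 (PPh3, DIAD, toluene) proceeds with inversion, as for menthol-type alcohols, and returns to 22.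

Step 6. The α-branched phosphonate may give an E/Z mixture at the new trisubstituted alkene, and the basic medium may deprotonate 8 at a γ-position and scramble its 2,3-alkene; either would feed the wrong C1 epimer or an uncyclisable isomer into step 9. Fallback, setting out from 8: base-free Wittig reaction with commercial 3-(triphenylphosphoranylidene)oxolan-2-one (toluene, 80 °C) to the lactone (3E)-3-[(2E)-3-({[tert-butyl(dimethyl)silyl]oxy}methyl)-7-methylocta-2,6-dien-1-ylidene]oxolan-2-one F6. Ring opening with MeNH(OMe)·HCl/Me3Al gives the Weinreb amide (2E,4E)-5-({[tert-butyl(dimethyl)silyl]oxy}methyl)-2-(2-hydroxyethyl)-N-methoxy-N,9-dimethyldeca-2,4,8-trienamide F7. Protection with 4-methoxybenzyl trichloroacetimidate and catalytic Sc(OTf)3 gives (2E,4E)-5-({[tert-butyl(dimethyl)silyl]oxy}methyl)-N-methoxy-2-{2-[(4-methoxyphenyl)methoxy]ethyl}-N,9-dimethyldeca-2,4,8-trienamide F8. DIBAL-H (THF, −78 °C) then gives 14 directly, bypassing 12 and 13.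

**Further compounds**
F1 | step 9 | (2S)-2-[(1R,6R)-3-({[tert-butyl(dimethyl)silyl]oxy}methyl)-6-(prop-1-en-2-yl)cyclohex-2-en-1-yl]-4-[(4-methoxyphenyl)methoxy]butanal | COc1ccc(COCC[C@H](C=O)[C@@H]2C=C(CO[Si](C)(C)C(C)(C)C)CC[C@H]2C(C)=C)cc1
F2 | step 9 | (1S,2R,4aR,8aR)-7-({[tert-butyl(dimethyl)silyl]oxy}methyl)-1-{2-[(4-methoxyphenyl)methoxy]ethyl}-4-methylidene-1,2,3,4,4a,5,6,8a-octahydronaphthalen-2-ol | COc1ccc(COCC[C@H]2[C@@H]3C=C(CO[Si](C)(C)C(C)(C)C)CC[C@H]3C(=C)C[C@H]2O)cc1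
F3 | step 9 | (1S,2R,4aR,8aR)-7-({[tert-butyl(dimethyl)silyl]oxy}methyl)-1-{2-[(4-methoxyphenyl)methoxy]ethyl}-4-methylidene-1,2,3,4,4a,5,6,8a-octahydronaphthalen-2-yl 2-[(4S)-2,2-dimethyl-1,3-dioxolan-4-yl]prop-2-enoate | COc1ccc(COCC[C@H]2[C@@H]3C=C(CO[Si](C)(C)C(C)(C)C)CC[C@H]3C(=C)C[C@H]2OC(=O)C(=C)[C@H]4COC(C)(C)O4)cc1
F4 | step 13 | (1R,4aS,8aS)-7-({[tert-butyl(dimethyl)silyl]oxy}methyl)-1-{2-[(4-methoxyphenyl)methoxy]ethyl}-4-methylidene-3,4,4a,5,6,8a-hexahydronaphthalen-2(1H)-one | COc1ccc(COCC[C@@H]2[C@H]3C=C(CO[Si](C)(C)C(C)(C)C)CC[C@@H]3C(=C)CC2=O)cc1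
F5 | step 13 | (1R,2R,4aS,8aS)-7-({[tert-butyl(dimethyl)silyl]oxy}methyl)-1-{2-[(4-methoxyphenyl)methoxy]ethyl}-4-methylidene-1,2,3,4,4a,5,6,8a-octahydronaphthalen-2-ol | COc1ccc(COCC[C@@H]2[C@H]3C=C(CO[Si](C)(C)C(C)(C)C)CC[C@@H]3C(=C)C[C@H]2O)cc1
F6 | step 6 | (3E)-3-[(2E)-3-({[tert-butyl(dimethyl)silyl]oxy}methyl)-7-methylocta-2,6-dien-1-ylidene]oxolan-2-one | O=C1OCC\C1=C/C=C(/CO[Si](C)(C)C(C)(C)C)CCC=C(C)C
F7 | step 6 | (2E,4E)-5-({[tert-butyl(dimethyl)silyl]oxy}methyl)-2-(2-hydroxyethyl)-N-methoxy-N,9-dimethyldeca-2,4,8-trienamide | CON(C)C(=O)/C(CCO)=C/C=C(/CO[Si](C)(C)C(C)(C)C)CCC=C(C)C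
F8 | step 6 | (2E,4E)-5-({[tert-butyl(dimethyl)silyl]oxy}methyl)-N-methoxy-2-{2-[(4-methoxyphenyl)methoxy]ethyl}-N,9-dimethyldeca-2,4,8-trienamide | CON(C)C(=O)/C(CCOCc1ccc(OC)cc1)=C/C=C(/CO[Si](C)(C)C(C)(C)C)CCC=C(C)C
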